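**Plan**

- Feature: in lignan numbering the chain C9–C8(OH)–C8'–C9' of the target is the carbon chain of L-malic acid with the hydroxyl already on C8. Ring A is C8–C7–O–C9'–C8' and ring B is C8'–C7'–O–C9–C8.
- Retrosynthesis: cut O–C9' (ring A) and C7'–O (ring B) to a pentaol, return C9 and C9' to the carboxyl level (bis-lactone), cut C8'–C7' (second aldol), then cut C8–C7 together with the lactone O–C9' bond (aldol–lactonization on the pivalaldehyde acetal of malic acid).
- Forward: L-malic acid → cis dioxolanone → aldol with silylated vanillin and lactonization (C8–C7, lactone of ring A) → acetal exchanged for OH/CO2Me → dianion aldol and second lactonization (C8'–C7', lactone of ring B) → LiAlH4 → ring B by benzylic cation closure, ring A by primary mesylate → desilylation.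
- Stereochemistry: C8 comes from L-malic acid, relayed through the acetal carbon (addition trans to tert-butyl, net retention). C7 comes from the closed aldol transition state. C8' comes from addition anti to the C8 alkoxide and is fixed by the cis ring fusion. C7' comes from the trans-selective cation ring closure.

Key step: step 3

Remark: the phenols are carried as triisopropylsilyl ethers, because they must pass lithium amides, lithium methoxide, LiAlH4 and Brønsted acid, which aryl tert-butyldimethylsilyl ethers tolerate less well.

**Route**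

Step 1
Reactants: 1 L-malic acid; 2 pivalaldehyde
Product: 3 (2S,4S)-2-tert-butyl-5-oxo-1,3-dioxolane-4-acetic acid (cis dioxolanone acid)
Conditions: 2 (1.5 equiv), TsOH·H2O (cat.), H2SO4 (cat.), pentane, reflux, Dean–Stark; recrystallization
Reagents that add atoms: none
Why: Acid-catalysed acetalization with azeotropic removal of water engages only the α-hydroxy acid unit in a five-membered 1,3-dioxolan-4-one; the cis isomer (tert-butyl and CH2CO2H on the same face) is thermodynamically favoured and should be obtained pure by crystallization, with C8 untouched.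

Step 2
Reactants: 4 vanillin
Product: 5 3-methoxy-4-(triisopropylsilyloxy)benzaldehyde
Conditions: iPr3SiCl, imidazole, DMF, rt
Reagents that add atoms: triisopropylsilyl chloride, CC(C)[Si](Cl)(C(C)C)C(C)C
Why: Imidazole-promoted silylation of the phenol (silyl ether formation) leaves the aldehyde untouched and involves no stereocentre.

Step 3
Reactants: 3 (2S,4S)-2-tert-butyl-5-oxo-1,3-dioxolane-4-acetic acid; 5 3-methoxy-4-(triisopropylsilyloxy)benzaldehyde
Product: 8 (2S,5R,6R)-2-tert-butyl-6-[3-methoxy-4-(triisopropylsilyloxy)phenyl]-1,3,7-trioxaspiro[4.4]nonane-4,8-dione (spiro dioxolanone γ-lactone), via dilithium enolate carboxylate 6 (not isolated), via aldol hydroxy acid 7 (not isolated)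
Conditions: LiN(SiMe3)2 (2.2 equiv), THF, −78 °C; 5, −78 °C; 1 M HCl (cold quench); then TsOH·H2O (cat.), CH2Cl2, rt
Reagents that add atoms: none
Why: Two equivalents of LiN(SiMe3)2 should give the dilithium carboxylate–enolate 6, in which C8 is trigonal and only the acetal carbon is stereogenic; the aldehyde carbon of 5 then bonds to C8 on the face trans to the tert-butyl group, so the C8–O bond ends where it was in L-malic acid (self-regeneration of the stereocentre, net retention) and C8 becomes quaternary. The addition is an aldol reaction of a ring-locked lithium enolate (enolate oxygen cis to the C8' methylene) through a closed, lithium-bridged chair transition state with the aryl group equatorial, which places the C7 oxygen syn to C8' and the aryl group cis to the C8 oxygen, i.e. 7R. Acidification gives γ-hydroxy acid 7, whose C7 hydroxyl attacks the C9' carboxyl in a 5-exo-trig acyl substitution (acid-catalysed lactonization) and closes the lactone form of ring A with loss of water. The closest known reaction type is the alkylation and aldol addition of lithium enolates of pivalaldehyde dioxolanones of α-hydroxy acids, including the dianion of this malic acid derivative, followed by lactonization of a γ-hydroxy acid. The step needs C-attack at the enolate, face selectivity at C8 (secured by the acetal tert-butyl group) and face selectivity at the aldehyde (secured by the fixed enolate geometry in the chair); low temperature and a cold acid quench should keep the aldolate from reverting.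

Step 4
Reactants: 8 spiro dioxolanone γ-lactone
Product: 9 methyl (2R,3R)-3-hydroxy-2-[3-methoxy-4-(triisopropylsilyloxy)phenyl]-5-oxooxolane-3-carboxylate (hydroxy ester lactone)
Conditions: HCl (1.25 M in MeOH), 0 °C → rt
Reagents that add atoms: methanol, CO
Why: Acid-catalysed transesterification of the acylal-type dioxolanone carbonyl by methanol should release pivalaldehyde and leave the tertiary hydroxyl and a methyl ester on C8 without touching a stereocentre, while the γ-lactone, the aryl silyl ether and the benzylic C7–O bond (deactivated by the adjacent oxygenated quaternary carbon) should survive; the exchange is made because an enolate at C8' with the acetal oxygen still on C8 would fragment by β-elimination, whereas a lithium alkoxide cannot leave.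

Step 5
Reactants: 9 hydroxy ester lactone; 5 3-methoxy-4-(triisopropylsilyloxy)benzaldehyde
Product: 12 (1R,2R,5R,6S)-1-hydroxy-2,6-bis[3-methoxy-4-(triisopropylsilyloxy)phenyl]-3,7-dioxabicyclo[3.3.0]octane-4,8-dione (hydroxy bis-lactone), via dilithium alkoxide enolate 10 (not isolated), via dilithium aldolate 11 (not isolated)
Conditions: LiN(iPr)2 (2.2 equiv), THF, −78 °C; 5, −78 → −20 °C; 1 M HCl
Reagents that add atoms: none
Why: This is a Fráter–Seebach-type dianion aldol addition with tandem lactonization: the aldehyde should add to C8' of 10 on the face anti to the C8 lithium alkoxide and the C7 aryl group, which is the face cis to the ester, and aldolate 11 closes the second lactone by 5-exo-trig acyl substitution with loss of methoxide, so that only the cis-fused 8'R bis-lactone can form while reversible addition returns mismatched aldolates; the 7'S (exo-aryl) carbinol drawn is expected to lactonize fastest, and this centre is set again in step 7.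

Step 6
Reactants: 12 hydroxy bis-lactone
Product: 13 (1R,2S,3R,4S)-2,3-bis(hydroxymethyl)-1,4-bis[3-methoxy-4-(triisopropylsilyloxy)phenyl]butane-1,2,4-triol (pentaol)
Conditions: LiAlH4 (5 equiv), THF, 0 °C → rt; H2O, aq. NaOH work-up
Reagents that add atoms: none
Why: Hydride reduction of both lactones by LiAlH4 to the diols breaks no C–O bond at C7, C7' or C8, so all four stereocentres should be retained and the aryl silyl ethers should survive.

Step 7
Reactants: 13 pentaol
Product: 14 (3S,4R,5S)-3-{(R)-hydroxy[3-methoxy-4-(triisopropylsilyloxy)phenyl]methyl}-4-(hydroxymethyl)-5-[3-methoxy-4-(triisopropylsilyloxy)phenyl]oxolan-3-ol (ring B closed, triol)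
Conditions: (1S)-(+)-10-camphorsulfonic acid (0.1 equiv), CH2Cl2, 0 °C
Reagents that add atoms: none
Why: In this acid-catalysed SN1 cyclodehydration the C7' benzylic alcohol (activated by the para silyloxy group, whereas C7 is deactivated by the oxygenated quaternary C8) should ionize to the benzylic cation, which the C9 hydroxyl captures in a 5-exo-trig closure of ring B with the aryl group trans to the C9' hydroxymethyl on C8' (2,3-trans, exo, 7'S), an outcome that does not depend on the C7' configuration of 13 and follows the known trans-selective cation closure of 2-aryl-tetrahydrofuran lignans.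

Step 8
Reactants: 14 ring-B triol
Product: 16 (1S,2R,5R,6S)-1-hydroxy-2,6-bis[3-methoxy-4-(triisopropylsilyloxy)phenyl]-3,7-dioxabicyclo[3.3.0]octane (bis-silyl ether of the target), via primary mesylate 15 (not isolated)
Conditions: MeSO2Cl (1.1 equiv), pyridine, −20 °C → rt
Reagents that add atoms: none
Why: Selective mesylation of the only primary alcohol should give 15, which the neutral C7 benzylic hydroxyl displaces in pyridine in a 5-exo-tet SN2 etherification that closes ring A (cis-fused by necessity) with retention at C7, because its C–O bond is not broken; the tertiary C8 hydroxyl stays free because it could only close a four-membered ring.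

Step 9
Reactants: 16 bis-silyl ether of the target
Product: 17 8-hydroxypinoresinol, (1S,2R,5R,6S)-1-hydroxy-2,6-bis(4-hydroxy-3-methoxyphenyl)-3,7-dioxabicyclo[3.3.0]octane
Conditions: Bu4NF (2.5 equiv), AcOH (2.5 equiv), THF, 0 °C
Reagents that add atoms: none
Why: Fluoride-induced cleavage of the two aryl silyl ethers (desilylation), buffered with acetic acid, should leave the furofuran, the tertiary alcohol and all stereocentres untouched.

**Compound list**

1 | L-malic acid | O[C@@H](CC(=O)O)C(=O)O | starting material
2 | pivalaldehyde | CC(C)(C)C=O | starting material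
3 | (2S,4S)-2-tert-butyl-5-oxo-1,3-dioxolane-4-acetic acid | CC(C)(C)[C@H]1O[C@@H](CC(=O)O)C(=O)O1 | intermediate
4 | vanillin | COc1cc(C=O)ccc1O | starting material
5 | 3-methoxy-4-(triisopropylsilyloxy)benzaldehyde | COc1cc(C=O)ccc1O[Si](C(C)C)(C(C)C)C(C)C | intermediate
6 | dilithium (2S)-2-tert-butyl-5-(carboxylatomethyl)-1,3-dioxol-4-olate (dianion of 3) | [Li+].[Li+].CC(C)(C)[C@H]1OC(CC(=O)[O-])=C([O-])O1 | intermediate
7 | (2S,4R)-2-tert-butyl-4-{(R)-hydroxy[3-methoxy-4-(triisopropylsilyloxy)phenyl]methyl}-5-oxo-1,3-dioxolane-4-acetic acid | CC(C)(C)[C@H]1O[C@@]([C@H](O)c2ccc(O[Si](C(C)C)(C(C)C)C(C)C)c(OC)c2)(CC(=O)O)C(=O)O1 | intermediate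
8 | (2S,5R,6R)-2-tert-butyl-6-[3-methoxy-4-(triisopropylsilyloxy)phenyl]-1,3,7-trioxaspiro[4.4]nonane-4,8-dione | CC(C)(C)[C@H]1O[C@@]2(CC(=O)O[C@@H]2c3ccc(O[Si](C(C)C)(C(C)C)C(C)C)c(OC)c3)C(=O)O1 | intermediate
9 | methyl (2R,3R)-3-hydroxy-2-[3-methoxy-4-(triisopropylsilyloxy)phenyl]-5-oxooxolane-3-carboxylate | O[C@@]1(CC(=O)O[C@@H]1c2ccc(O[Si](C(C)C)(C(C)C)C(C)C)c(OC)c2)C(=O)OC | intermediate
10 | dilithium alkoxide–enolate of 9 | [Li+].[Li+].[O-][C@@]1(C=C([O-])O[C@@H]1c2ccc(O[Si](C(C)C)(C(C)C)C(C)C)c(OC)c2)C(=O)OC | intermediate
11 | dilithium aldolate (C8 and C7' alkoxides, 8'R,7'S) | [Li+].[Li+].[O-][C@@]1([C@@H]([C@H]([O-])c2ccc(O[Si](C(C)C)(C(C)C)C(C)C)c(OC)c2)C(=O)O[C@@H]1c3ccc(O[Si](C(C)C)(C(C)C)C(C)C)c(OC)c3)C(=O)OC | intermediate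
12 | (1R,2R,5R,6S)-1-hydroxy-2,6-bis[3-methoxy-4-(triisopropylsilyloxy)phenyl]-3,7-dioxabicyclo[3.3.0]octane-4,8-dione | COc1cc([C@H]2OC(=O)[C@]3(O)[C@@H](c4ccc(O[Si](C(C)C)(C(C)C)C(C)C)c(OC)c4)OC(=O)[C@H]23)ccc1O[Si](C(C)C)(C(C)C)C(C)C | intermediate
13 | (1R,2S,3R,4S)-2,3-bis(hydroxymethyl)-1,4-bis[3-methoxy-4-(triisopropylsilyloxy)phenyl]butane-1,2,4-triol | COc1cc([C@@H](O)[C@@H](CO)[C@](O)(CO)[C@H](O)c2ccc(O[Si](C(C)C)(C(C)C)C(C)C)c(OC)c2)ccc1O[Si](C(C)C)(C(C)C)C(C)C | intermediate
14 | (3S,4R,5S)-3-{(R)-hydroxy[3-methoxy-4-(triisopropylsilyloxy)phenyl]methyl}-4-(hydroxymethyl)-5-[3-methoxy-4-(triisopropylsilyloxy)phenyl]oxolan-3-ol | COc1cc([C@H]2OC[C@](O)([C@H](O)c3ccc(O[Si](C(C)C)(C(C)C)C(C)C)c(OC)c3)[C@@H]2CO)ccc1O[Si](C(C)C)(C(C)C)C(C)C | intermediate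
15 | primary (C9') methanesulfonate of 14 | COc1cc([C@H]2OC[C@](O)([C@H](O)c3ccc(O[Si](C(C)C)(C(C)C)C(C)C)c(OC)c3)[C@@H]2COS(C)(=O)=O)ccc1O[Si](C(C)C)(C(C)C)C(C)C | intermediate
16 | (1S,2R,5R,6S)-1-hydroxy-2,6-bis[3-methoxy-4-(triisopropylsilyloxy)phenyl]-3,7-dioxabicyclo[3.3.0]octane | COc1cc([C@H]2OC[C@]3(O)[C@@H](c4ccc(O[Si](C(C)C)(C(C)C)C(C)C)c(OC)c4)OC[C@H]23)ccc1O[Si](C(C)C)(C(C)C)C(C)C | intermediate
17 | 8-hydroxypinoresinol | COc1cc([C@H]2OC[C@]3(O)[C@@H](c4ccc(O)c(OC)c4)OC[C@H]23)ccc1O | target

**Step count**

Total: 9 steps. Longest linear sequence: 8 steps (steps 1 and 3–9 from L-malic acid); step 2 is a one-step branch whose product is used twice.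

**Steps most likely to fail**

Step 5. The aldolate may revert on warming before it lactonizes, lactonization may stay incomplete, or the released methoxide may attack the lactone or the aryl silyl ethers. The fallback separates addition and lactonization and avoids strong base. It sets out from 9: silylation with Me3SiOSO2CF3/Et3N (CH2Cl2, 0 °C) would give the bis(trimethylsilyl) ketene acetal–silyl ether F1. A BF3·OEt2-promoted Mukaiyama aldol addition to 5 at −78 °C, on the face of C8' away from the OSiMe3 and aryl groups, followed by aqueous acid would give the dihydroxy ester lactone F2. Catalytic TsOH in toluene would then close the second lactone, and the route is rejoined at 12.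

Step 7. The benzylic cation may be captured by the wrong nucleophile (the C7 hydroxyl, giving a 2,5-diaryl tetrahydrofuran, or the other aryl ring in a Friedel–Crafts closure), or the product may ionize again on prolonged exposure to acid. The fallback forms no cation. It sets out from 13, used as the single 7'S isomer (secured by purifying 12): MeSO2Cl (2.1 equiv) in pyridine at −20 °C would give the bis(primary mesylate) F3. On warming, F3 should close both rings by SN2 displacement at C9 and C9' with retention at both benzylic carbons, and the route is rejoined at 16, bypassing 14.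

Step 3. The lithium aldolate may revert before the quench, and discrimination between the two faces of the aldehyde (the C7 configuration) may be poor. The fallback makes the addition irreversible and moves it to an open transition state. It sets out from 3: the dianion is silylated (LiN(SiMe3)2, then Me3SiCl) to the bis(trimethylsilyl) ketene acetal–silyl ester F4. Under BF3·OEt2 (CH2Cl2, −78 °C) F4 should add to 5 trans to the tert-butyl group with the aryl group next to the smaller ring oxygen, an arrangement that leads to the same 7R carbinol. Aqueous HCl removes silicon to give hydroxy acid 7, which lactonizes as before, and the route is rejoined at 8.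

**Further compounds**

F1 | step 5 | methyl (2R,3R)-2-[3-methoxy-4-(triisopropylsilyloxy)phenyl]-3,5-bis(trimethylsilyloxy)-2,3-dihydrofuran-3-carboxylate | C[Si](C)(C)O[C@@]1(C=C(O[Si](C)(C)C)O[C@@H]1c2ccc(O[Si](C(C)C)(C(C)C)C(C)C)c(OC)c2)C(=O)OC
F2 | step 5 | methyl (2R,3R,4R)-3-hydroxy-4-{(S)-hydroxy[3-methoxy-4-(triisopropylsilyloxy)phenyl]methyl}-2-[3-methoxy-4-(triisopropylsilyloxy)phenyl]-5-oxooxolane-3-carboxylate | O[C@@]1([C@@H]([C@H](O)c2ccc(O[Si](C(C)C)(C(C)C)C(C)C)c(OC)c2)C(=O)O[C@@H]1c3ccc(O[Si](C(C)C)(C(C)C)C(C)C)c(OC)c3)C(=O)OC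
F3 | step 7 | bis(primary methanesulfonate) of pentaol 13 (at C9 and C9') | COc1cc([C@@H](O)[C@@H](COS(C)(=O)=O)[C@](O)(COS(C)(=O)=O)[C@H](O)c2ccc(O[Si](C(C)C)(C(C)C)C(C)C)c(OC)c2)ccc1O[Si](C(C)C)(C(C)C)C(C)C
F4 | step 3 | trimethylsilyl [(2S)-2-tert-butyl-5-(trimethylsilyloxy)-1,3-dioxol-4-yl]acetate | CC(C)(C)[C@H]1OC(CC(=O)O[Si](C)(C)C)=C(O[Si](C)(C)C)O1
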